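**Assumptions.** The SMILES is read as (2R,7R,8R,3E,11E) in cembrane numbering (C1 = ring-fusion sp2 carbon, C2 = O–CH, C7/C8 = epoxide, C16 = ring OCH2, C17 = CH2OAc); this numbering is used for all intermediates. Geranyl bromide, 1-(trimethylsilyl)propyne, methallyl alcohol, 3-bromo-2-(bromomethyl)prop-1-ene, the D-fructose-derived Shi ketone and (S)-Me-CBS are taken as commercial.

**Retrosynthetic overview**
1. The dihydrofuran is formed last: ring-closing metathesis of a C2–O-(2-acetoxymethyl)allyl ether onto a C1 exo-methylene (C1=C15, loses ethylene).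
2. C2 (R) is set by CBS reduction of the macrocyclic cross-conjugated dienone.
3. The 14-membered ring is formed first, by Nozaki–Hiyama–Kishi closure of C2–C3 (E-vinyl iodide onto a 2-methylidene aldehyde).
4. C14–C1–C2 comes from methallyl alcohol dianion alkylating a C13 allylic chloride; the (7R,8R)-epoxide comes from Shi epoxidation of the only electron-rich olefin of the acyclic triene.
5. The triene comes from geranyl bromide by propargylation, Negishi carboalumination–iodination and SeO2 oxidation.

**Route**

Step 1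
Reactants: 1 geranyl bromide; 2 1-(trimethylsilyl)propyne
Product: 3 (5E)-6,10-dimethylundeca-5,9-dien-1-yne
Conditions: 2, n-BuLi, THF, −78 °C; add 1, −78 → 0 °C; then TBAF, rt (one pot)
Reagents that add atoms: 2, CC#C[Si](C)(C)C (C3 unit; silyl group removed)
Why: Propargylation with 3-lithio-1-TMS-propyne is a clean SN2 at the primary allylic bromide, and fluoride then removes the silyl group; no stereocentre is formed.

Step 2
Reactants: 3
Product: 4 (1E,5E)-1-iodo-2,6,10-trimethylundeca-1,5,9-triene
Conditions: AlMe3, Cp2ZrCl2, CH2Cl2, 0 °C → rt; then I2, THF, −30 → 0 °C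
Reagents that add atoms: trimethylaluminium, C[Al](C)C (CH3); iodine, II (I)
Why: Negishi Zr-catalysed carboalumination is a syn, terminal-Al addition and iodinolysis proceeds with retention, so the E-vinyl iodide (future C3=C4) is fixed.

Step 3
Reactants: 4
Product: 5 (2E,6E,10E)-11-iodo-2,6,10-trimethylundeca-2,6,10-trien-1-ol
Conditions: SeO2 (cat.), t-BuOOH, salicylic acid (cat.), CH2Cl2, rt; NaBH4/MeOH work-up
Reagents that add atoms: selenium dioxide, O=[Se]=O (O; turned over by t-BuOOH, CC(C)(C)OO)
Why: SeO2/TBHP allylic oxidation (ene then [2,3] shift) picks the E-methyl of the terminal, most electron-rich olefin and gives the E-allylic alcohol (C13–OH).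

Step 4
Reactants: 5
Product: 6 (1E,5E,9E)-11-chloro-1-iodo-2,6,10-trimethylundeca-1,5,9-triene
Conditions: MsCl, LiCl, s-collidine, DMF, 0 °C
Reagents that add atoms: lithium chloride, [Li+].[Cl-] (Cl; MsCl, CS(=O)(=O)Cl, is the activator)
Why: Collington–Meyers chlorination converts the primary allylic alcohol to the chloride by SN2 without allylic transposition or E/Z loss.

Step 5
Reactants: 6
Product: 7 (2R,3R)-2-[(3E)-5-chloro-4-methylpent-3-en-1-yl]-3-[(3E)-4-iodo-3-methylbut-3-en-1-yl]-2-methyloxirane
Conditions: D-fructose-derived Shi ketone (0.3 equiv), Oxone (about 1.1 equiv active O), K2CO3, Bu4NHSO4, MeCN–DMM/aq. borate buffer (pH 10.5), 0 °C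
Reagents that add atoms: Oxone (KHSO5), [K+].[O-]S(=O)(=O)OO (O)
Why: In the Shi epoxidation the vinyl iodide and the allylic-chloride olefin are inductively deactivated, so only the central trisubstituted olefin reacts; the spiro transition state of the D-fructose ketone gives the (R,R)-epoxide (C7 R, C8 R).

Step 6
Reactants: 7; 8 2-methylprop-2-en-1-ol (methallyl alcohol)
Product: 9 (5E)-8-[(2R,3R)-3-[(3E)-4-iodo-3-methylbut-3-en-1-yl]-2-methyloxiran-2-yl]-5-methyl-2-methylideneoct-5-en-1-ol
Conditions: 8, n-BuLi (1.95 equiv per 8), TMEDA, Et2O, 0 °C → rt; then 7, THF, −78 → −30 °C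
Reagents that add atoms: 8, CC(=C)CO (CH2=C(CH2OH)CH2– unit)
Why: The methallyl alcohol dianion is a symmetric 2-substituted allyl anion, so only SN2 at the primary allylic chloride matters; this installs C14, C1(=CH2) and C2 in one step, and the epoxide and vinyl iodide are much slower electrophiles at −78 °C.

Step 7
Reactants: 9
Product: 10 (5E)-8-[(2R,3R)-3-[(3E)-4-iodo-3-methylbut-3-en-1-yl]-2-methyloxiran-2-yl]-5-methyl-2-methylideneoct-5-enal
Conditions: activated MnO2, CH2Cl2, rt
Reagents that add atoms: none
Why: MnO2 oxidises only the allylic alcohol, giving the non-enolisable 2-alkylacrolein without touching the epoxide or vinyl iodide.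

Step 8
Reactants: 10
Product: 11 (3E,7R,8R,11E)-7,8-epoxy-4,8,12-trimethyl-1-methylidenecyclotetradeca-3,11-dien-2-ol (about 1:1 at C2)
Conditions: CrCl2 (10 equiv), NiCl2 (1 mol % of Cr), DMSO–THF, rt, syringe-pump addition (final about 3 mM)
Reagents that add atoms: none
Why: The Nozaki–Hiyama–Kishi reaction adds the vinyl-chromium 1,2 to the aldehyde with retention of the E-olefin and closes the 14-membered ring; C2 is not controlled here and is corrected in steps 9–10.

Step 9
Reactants: 11
Product: 12 (3E,7R,8R,11E)-7,8-epoxy-4,8,12-trimethyl-1-methylidenecyclotetradeca-3,11-dien-2-one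
Conditions: Dess–Martin periodinane, NaHCO3, CH2Cl2, 0 °C
Reagents that add atoms: none
Why: Buffered Dess–Martin oxidation converges both C2 epimers to one dienone under conditions that spare the epoxide.

Step 10
Reactants: 12
Product: 13 (2R,3E,7R,8R,11E)-7,8-epoxy-4,8,12-trimethyl-1-methylidenecyclotetradeca-3,11-dien-2-ol
Conditions: (S)-Me-CBS (1 equiv), catecholborane, toluene, −78 °C
Reagents that add atoms: none
Why: Corey–Bakshi–Shibata 1,2-reduction under catalyst control; I assume the α-branched 1-alkylvinyl arm (C1) is the large group and the α-H alkenyl arm (C3) the small one, in which case the (S)-catalyst gives 2R (to be confirmed by Mosher analysis).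

Step 11
Reactants: 13; 14 3-bromo-2-(bromomethyl)prop-1-ene
Product: 15 2-({[(2R,3E,7R,8R,11E)-7,8-epoxy-4,8,12-trimethyl-1-methylidenecyclotetradeca-3,11-dien-2-yl]oxy}methyl)prop-2-en-1-yl acetate
Conditions: NaH, 14 (5 equiv), Bu4NI (cat.), THF–DMF, 0 °C → rt; then CsOAc (excess), rt (one pot)
Reagents that add atoms: 14, C=C(CBr)CBr (CH2–C(=CH2)–CH2 unit); caesium acetate, CC(=O)[O-].[Cs+] (OAc)
Why: Williamson etherification of the C2 alkoxide (C2–O bond untouched, so 2R is retained) followed by SN2 displacement of the remaining allylic bromide by acetate.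

Step 12
Reactants: 15
Product: 16 lobophynin B
Conditions: Hoveyda–Grubbs II or Stewart–Grubbs catalyst (10–20 mol %), toluene (2 mM), 80 °C, Ar sparge
Reagents that add atoms: none
Why: Ring-closing metathesis of the two 1,1-disubstituted olefins forms the tetrasubstituted C1=C15 bond of the 2,5-dihydrofuran with loss of ethylene; the trisubstituted ring olefins, epoxide and acetate are inert, and no stereocentre is touched.

**Compound list**
1 | geranyl bromide, (2E)-1-bromo-3,7-dimethylocta-2,6-diene | CC(C)=CCC/C(C)=C/CBr | starting material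
2 | 1-(trimethylsilyl)propyne | CC#C[Si](C)(C)C | starting material
3 | (5E)-6,10-dimethylundeca-5,9-dien-1-yne | CC(C)=CCC/C(C)=C/CCC#C | intermediate
4 | (1E,5E)-1-iodo-2,6,10-trimethylundeca-1,5,9-triene | CC(C)=CCC/C(C)=C/CC/C(C)=C/I | intermediate
5 | (2E,6E,10E)-11-iodo-2,6,10-trimethylundeca-2,6,10-trien-1-ol | OC/C(C)=C/CC/C(C)=C/CC/C(C)=C/I | intermediate
6 | (1E,5E,9E)-11-chloro-1-iodo-2,6,10-trimethylundeca-1,5,9-triene | ClC/C(C)=C/CC/C(C)=C/CC/C(C)=C/I | intermediate
7 | (2R,3R)-2-[(3E)-5-chloro-4-methylpent-3-en-1-yl]-3-[(3E)-4-iodo-3-methylbut-3-en-1-yl]-2-methyloxirane | ClC/C(C)=C/CC[C@@]1(C)O[C@@H]1CC/C(C)=C/I | intermediate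
8 | 2-methylprop-2-en-1-ol (methallyl alcohol) | CC(=C)CO | starting material
9 | (5E)-8-[(2R,3R)-3-[(3E)-4-iodo-3-methylbut-3-en-1-yl]-2-methyloxiran-2-yl]-5-methyl-2-methylideneoct-5-en-1-ol | OCC(=C)CC/C(C)=C/CC[C@@]1(C)O[C@@H]1CC/C(C)=C/I | intermediate
10 | (5E)-8-[(2R,3R)-3-[(3E)-4-iodo-3-methylbut-3-en-1-yl]-2-methyloxiran-2-yl]-5-methyl-2-methylideneoct-5-enal | O=CC(=C)CC/C(C)=C/CC[C@@]1(C)O[C@@H]1CC/C(C)=C/I | intermediate
11 | (3E,7R,8R,11E)-7,8-epoxy-4,8,12-trimethyl-1-methylidenecyclotetradeca-3,11-dien-2-ol, C2 epimer mixture | C=C1CC/C(C)=C/CC[C@@]2(C)O[C@@H]2CC/C(C)=C/C1O | intermediate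
12 | (3E,7R,8R,11E)-7,8-epoxy-4,8,12-trimethyl-1-methylidenecyclotetradeca-3,11-dien-2-one | C=C1CC/C(C)=C/CC[C@@]2(C)O[C@@H]2CC/C(C)=C/C1=O | intermediate
13 | (2R,3E,7R,8R,11E)-7,8-epoxy-4,8,12-trimethyl-1-methylidenecyclotetradeca-3,11-dien-2-ol | C=C1CC/C(C)=C/CC[C@@]2(C)O[C@@H]2CC/C(C)=C/[C@H]1O | intermediate
14 | 3-bromo-2-(bromomethyl)prop-1-ene | C=C(CBr)CBr | starting material
15 | 2-({[(2R,3E,7R,8R,11E)-7,8-epoxy-4,8,12-trimethyl-1-methylidenecyclotetradeca-3,11-dien-2-yl]oxy}methyl)prop-2-en-1-yl acetate | C=C1CC/C(C)=C/CC[C@@]2(C)O[C@@H]2CC/C(C)=C/[C@H]1OCC(=C)COC(C)=O | intermediate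
16 | lobophynin B | CC(=O)OCC1=C2CC/C(C)=C/CC[C@@]3(C)O[C@@H]3CC/C(C)=C/[C@H]2OC1 | target

**Totals.** 12 steps; longest linear sequence 12 (from geranyl bromide); no protecting groups.

**Three steps most likely to fail, with fallbacks**
1. **Step 10 (CBS on a ketone flanked by two alkenyl groups).** Which arm behaves as "large" is not certain, so both the ee and the sense are at risk. Fallback: skip the carboalumination and carry the terminal alkyne of 3 through steps 3–7; close the ring by intramolecular acetylide addition to the aldehyde; oxidise and CBS-reduce the ynone, where the alkynyl group is unambiguously the small one; then build (E)-C3=C4(Me) by hydroxyl-directed Red-Al/I2 and Pd-catalysed methylation, and rejoin at 13.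
2. **Step 12 (RCM to a tetrasubstituted dihydrofuran olefin).** Fallback: build C1=C15 before ring closure and form the furan ring by etherification. Use a C1 vinyl halide carrying a C15(CH2OSiR3)2 unit (from 1,3-bis(silyloxy)acetone via its gem-dibromo-olefin and a B-alkyl Suzuki coupling at C14), close the macrocycle at C1–C2, then desilylate, cyclise the C2–OH onto the cis CH2–X by intramolecular Williamson reaction, and acetylate the remaining CH2OH.
3. **Step 6 (dilithio methallyl alcohol with a vinyl iodide and an epoxide present).** Li–I exchange or epoxide opening could compete. Fallback: replace the dianion with the Grignard reagent of 2-(chloromethyl)-3-(tert-butyldimethylsilyloxy)prop-1-ene under Cu catalysis (Li2CuCl4), then remove the silyl group with TBAF; this costs one step but avoids a hard organolithium.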